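Initiator meets free monomer in a closed flask.

    free monomer + living end → monomer in chains + living end, rate k1*[living end]*[free monomer] (k1 = 0.31 M⁻¹ s⁻¹)
    free monomer + initiator → living end + monomer in chains (k2 = 1.5 × 10⁻⁴ M⁻¹ s⁻¹)
    free monomer + initiator → spent initiator (k3 = 3.8 × 10⁻⁵ M⁻¹ s⁻¹)
    free monomer → uncatalysed product (k4 = 1.9 × 10⁻⁶ s⁻¹)
free monomer 0.20 M; initiator 2.0 mM; time 12 h
1. average number of monomer units in a chain (chains begun, living or dead) at 12 h
2. part of the free monomer that has reacted at 12 h
- the average divides the monomer in chains by the number of chains begun, living and dead together
- run time (flask): 12 h

The growth constant of a living end stands far above the starting constant of initiator, so in my reckoning ends keep arising while the free monomer is used. One number carries the reckoning: 0.0484, the start number w, which is the starting constant over the growth constant, times the charge of free monomer over that of initiator. Let x be the part of the initiator charge standing as living ends, and f the part of the free monomer charge gone into chains. Dividing the two rates gives x squared equal to 2 w f, times the mean part of the initiator remaining over the monomer used. Each end costs 1.25 of initiator, the spent route counted. The uncatalysed half-life is long against the run, so my reckoning sets f to one.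

If the initiator never fell, x would be 0.311, giving 321 units per chain. If it stood at its end level from the start, x would be 0.256, giving 390. In this reckoning the flask lies between, because its initiator falls from the one level to the other. Since x grows about as the root of f, the mean loss over the monomer used is about 0.667 of the end loss. That gives x of 0.273 and 366 units per chain. At that number of ends, free monomer has a time constant of 1.64 h, so my reckoning, which holds that number over the whole run, has nearly all reacted by 12 h.

The forecast gives 363 and 99.8 %, holding that “only about a third of the initiator is consumed”; my chain length stands above its figure.

The flask gives 363 and 99.8 %. Free monomer, the limiting reagent, is down to 0.22 % of its charge, less than the initiator's 66 %. Setting f to the 97.6 % in chains, the start number gives x of 0.270 and 361 units per chain.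

Read at 5.0 h, the same flask has 83.4 % in chains, so the start number gives x of 0.252 and 331 units per chain. The computed value for that reading is 332.

All constants belong to no real substance; no experiment stands behind them.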